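The six-membered ring is disconnected at C4–C5 and C1–C6 (numbering: C1 ketone, C2 bearing C7, C3, C4 tigloyloxy, C5 isopropyl, C6 acetoxy). The feature exploited is the 1,4-relationship of the C1 ketone and the C4 oxygen across the C2=C3 alkene that carries C7: this is what remains when the oxygen bridge of a 2-silyloxyfuran [4+2] adduct is opened. One copper–bis(oxazoline)-catalysed cycloaddition of a 3-(silyloxymethyl)-2-silyloxyfuran (C1–C4, C7) with an N-(E)-enoyl oxazolidinone (C5, C6), then fluoride collapse of the bridged silyl ketal, should give the carbocycle, the enone, the C4 carbinol cis to isopropyl and the C5 configuration. Excision of the imide carbon, two tigloylations and a face-selective C6 acetoxylation complete the target.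

Key step: step 4

Remarks on the chemistry

- Assumption: C6 of the β-keto imide and β-keto ester stages is drawn as the epimer trans to isopropyl (it is enolisable and is erased by decarboxylation), and the sense of induction of the copper complex is taken from the square-planar chelate model, which calls for the (R,R) ligand.
- t-Bu-box is 2,2'-(propane-2,2-diyl)bis[(4R)-4-tert-butyl-4,5-dihydro-1,3-oxazole].
- The furan is metalated as the dilithio derivative of the free alcohol. A silyl ether at C7 would be liable to 1,4 O-to-C migration onto the lithiated neighbouring carbon.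
- Both silyl groups of the diene are TIPS and are installed in one operation. The primary TIPS ether should outlast the mild fluoride that opens the ketal, and its loss there would be harmless because it is removed two steps later.
- The imide is exchanged for a fluoride-labile ester so that decarboxylation and C7 deprotection occur together near room temperature. Hot Krapcho conditions could dehydrate the γ-hydroxy enone β-keto ester to a phenol.

Step 1
Reactants: 1 furan-3-ylmethanol
Product: 4 3-(hydroxymethyl)furan-2(5H)-one, via 2-lithio-3-(lithiooxymethyl)furan 2 (not isolated), via dimethyl [3-(hydroxymethyl)furan-2-yl]boronate 3 (not isolated)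
Conditions: n-BuLi (2.2 equiv), THF, −78 to 0 °C; B(OMe)3, −78 °C to rt; AcOH, then 30% H2O2, 0 °C to rt
Reagents that add atoms: hydrogen peroxide, OO (oxygen at the lactone carbonyl carbon of 4); n-butyllithium, [Li]CCCC (lithium in 2); trimethyl borate, COB(OC)OC (boron group in 3)
Why: Directed ortho-lithiation, in which the lithium alkoxide steers the second equivalent of base to the adjacent furan carbon, followed by borylation and peroxide oxidation of the C–B bond, gives the 2-hydroxyfuran, which tautomerises to the butenolide; no stereocenter is formed.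

Step 2
Reactants: 4 3-(hydroxymethyl)furan-2(5H)-one
Product: 5 2-(triisopropylsilyloxy)-3-[(triisopropylsilyloxy)methyl]furan
Conditions: TIPSOTf (2.3 equiv), Et3N (3.5 equiv), CH2Cl2, 0 °C to rt
Reagents that add atoms: triisopropylsilyl trifluoromethanesulfonate, CC(C)[Si](OS(=O)(=O)C(F)(F)F)(C(C)C)C(C)C
Why: Silyl dienolate formation by soft enolisation: the silyl triflate silylates the primary alcohol and, with Et3N removing the γ-proton, the lactone carbonyl oxygen, so that either butenolide tautomer converges on the aromatic 2-silyloxyfuran.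

Step 3
Reactants: 6 (E)-4-methylpent-2-enoic acid; 7 oxazolidin-2-one
Product: 9 3-[(E)-4-methylpent-2-enoyl]oxazolidin-2-one, via pivalic mixed anhydride 8 (not isolated)
Conditions: PivCl, Et3N, THF, −20 °C; then LiCl, 7, −20 °C to rt
Reagents that add atoms: pivaloyl chloride, CC(C)(C)C(=O)Cl (pivaloyl group of 8 only; none of its atoms remain in 9)
Why: N-acylation of the oxazolidinone through the mixed pivalic anhydride with LiCl/Et3N activation is a standard mild imide synthesis that leaves the E alkene untouched.

Step 4
Reactants: 5 2-(triisopropylsilyloxy)-3-[(triisopropylsilyloxy)methyl]furan; 9 3-[(E)-4-methylpent-2-enoyl]oxazolidin-2-one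
Product: 11 (4R,5R,6R)-4-hydroxy-6-(2-oxo-1,3-oxazolidine-3-carbonyl)-5-(propan-2-yl)-2-{[tri(propan-2-yl)silyl]oxymethyl}cyclohex-2-en-1-one, via bridged silyl ketal 10 (not isolated)
Conditions: [Cu((R,R)-t-Bu-box)](SbF6)2 (10 mol %, from CuCl2, ligand and AgSbF6), CH2Cl2, −78 to −40 °C; then TBAF/AcOH (1:1, 1.5 equiv), THF, −40 to 0 °C
Reagents that add atoms: none
Why: Proposed new method: the imide chelates divalent copper in a square-planar complex with the enoyl group s-cis, the unsubstituted α-carbon of the silyloxyfuran (future C4) bonds to the β-carbon (C5) and C6 then bonds to the silyloxy-bearing carbon (C1), in concert or by closure of the copper enolate on the silyloxyfuranium ion, to give bridged silyl ketal 10; buffered fluoride then removes the ketal silyl group and the alkoxide collapses to the C1 ketone, breaking the C1–O bridge bond and leaving the C4 hydroxyl beside the now conjugated C2=C3 alkene. The closest known reaction types are the copper–bis(oxazoline) Diels–Alder reaction of furan with N-acryloyl oxazolidinone and Lewis-acid vinylogous Mukaiyama–Michael additions of 2-silyloxyfurans to N-enoyl oxazolidinones, which normally end at the butenolide after silyl transfer; leaving out any protic silyl scavenger and using the slowly transferred TIPS group are meant to let the second bond form. The cyclohexene ring (C1–C6) is closed by the intermolecular endo [4+2] cycloaddition itself, both new bonds (C4–C5 and C1–C6) lying in that ring, with the furan oxygen as a transient one-atom bridge. C5 is set by the ligand, whose tert-butyl group beside the enoyl arm should leave the Re face of the β-carbon open; C4 follows from the endo arrangement, which puts isopropyl exo, on the side of the oxygen bridge and hence cis to the C4 oxygen; C6 follows from the E alkene (trans to isopropyl) and is in any case the stable epimer of the enolisable β-keto imide. The step needs head-to-tail regiochemistry, secured by the polarised diene (silyloxy carbon to acyl-bearing carbon), endo and facial selectivity from the chelate, and desilylation of the ketal in preference to the primary TIPS ether, secured by the much greater lability of the bridgehead silyl ketal.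

Step 5
Reactants: 11 (4R,5R,6R)-4-hydroxy-6-(2-oxo-1,3-oxazolidine-3-carbonyl)-5-(propan-2-yl)-2-{[tri(propan-2-yl)silyl]oxymethyl}cyclohex-2-en-1-one
Product: 12 2-(trimethylsilyl)ethyl (1R,5R,6R)-5-hydroxy-2-oxo-6-(propan-2-yl)-3-{[tri(propan-2-yl)silyl]oxymethyl}cyclohex-3-ene-1-carboxylate
Conditions: Me3SiCH2CH2OH (5 equiv), Yb(OTf)3 (10 mol %), CH2Cl2, rt
Reagents that add atoms: 2-(trimethylsilyl)ethanol, C[Si](C)(C)CCO
Why: Lewis-acid-catalysed alcoholysis of an N-acyl oxazolidinone, in which the oxophilic lanthanide chelates the imide carbonyls and the alcohol attacks the exocyclic acyl carbon, exchanges the auxiliary for a fluoride-labile ester under neutral conditions while C6 remains the equilibrated trans epimer.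

Step 6
Reactants: 12 2-(trimethylsilyl)ethyl (1R,5R,6R)-5-hydroxy-2-oxo-6-(propan-2-yl)-3-{[tri(propan-2-yl)silyl]oxymethyl}cyclohex-3-ene-1-carboxylate
Product: 14 (4R,5S)-4-hydroxy-2-(hydroxymethyl)-5-(propan-2-yl)cyclohex-2-en-1-one, via β-keto acid 13 (not isolated)
Conditions: TBAF (3 equiv), THF, 0 °C to rt; then AcOH, 40 °C
Reagents that add atoms: none
Why: Fluoride-induced fragmentation of the 2-(trimethylsilyl)ethyl ester (β-elimination with release of ethene) gives the β-keto carboxylate, which decarboxylates after acidification near room temperature, while the same fluoride cleaves the primary TIPS ether; C4 and C5 are not enolisable and keep their configuration.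

Step 7
Reactants: 14 (4R,5S)-4-hydroxy-2-(hydroxymethyl)-5-(propan-2-yl)cyclohex-2-en-1-one; 15 tigloyl chloride [(E)-2-methylbut-2-enoyl chloride]
Product: 16 [(3R,4S)-3-{[(E)-2-methylbut-2-enoyl]oxy}-6-oxo-4-(propan-2-yl)cyclohex-1-en-1-yl]methyl (E)-2-methylbut-2-enoate
Conditions: 15 (2.5 equiv), pyridine, DMAP (cat.), CH2Cl2, 0 °C to rt
Reagents that add atoms: none
Why: Acyl chloride esterification of both hydroxyls under nucleophilic catalysis, with pyridine instead of a trialkylamine to avoid vinylketene formation and deconjugation of the tigloyl group, retains the C4 configuration because no C–O bond at carbon is broken.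

Step 8
Reactants: 16 [(3R,4S)-3-{[(E)-2-methylbut-2-enoyl]oxy}-6-oxo-4-(propan-2-yl)cyclohex-1-en-1-yl]methyl (E)-2-methylbut-2-enoate
Product: 17 [(3S,4S,5R)-5-acetyloxy-3-{[(E)-2-methylbut-2-enoyl]oxy}-6-oxo-4-(propan-2-yl)cyclohex-1-en-1-yl]methyl (E)-2-methylbut-2-enoate (CNP0218511.1)
Conditions: Mn(OAc)3·2H2O (4 equiv), benzene–AcOH (10:1), 80 °C
Reagents that add atoms: manganese triacetate dihydrate, CC(=O)[O-].CC(=O)[O-].CC(=O)[O-].[Mn+3].O.O (one acetoxy group)
Why: Mn(OAc)3 α'-acetoxylation of an enone: the manganese enolate formed at C6, the only enolisable α'-position, should take up acetate on the face opposite the cis-disposed C4 tigloyloxy and C5 isopropyl groups, which is also the equatorial, thermodynamically preferred arrangement trans to isopropyl.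

Compound list

1 | furan-3-ylmethanol | OCc1ccoc1 | starting material
2 | 2-lithio-3-(lithiooxymethyl)furan (not isolated) | [Li]OCc1ccoc1[Li] | intermediate
3 | dimethyl [3-(hydroxymethyl)furan-2-yl]boronate (not isolated) | COB(OC)c1occc1CO | intermediate
4 | 3-(hydroxymethyl)furan-2(5H)-one | O=C1OCC=C1CO | intermediate
5 | 2-(triisopropylsilyloxy)-3-[(triisopropylsilyloxy)methyl]furan | CC(C)[Si](OCc1ccoc1O[Si](C(C)C)(C(C)C)C(C)C)(C(C)C)C(C)C | intermediate
6 | (E)-4-methylpent-2-enoic acid | CC(C)/C=C/C(=O)O | starting material
7 | oxazolidin-2-one | O=C1NCCO1 | starting material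
8 | (E)-4-methylpent-2-enoic pivalic anhydride (not isolated) | CC(C)/C=C/C(=O)OC(=O)C(C)(C)C | intermediate
9 | 3-[(E)-4-methylpent-2-enoyl]oxazolidin-2-one | CC(C)/C=C/C(=O)N1CCOC1=O | intermediate
10 | 3-{[3-exo-isopropyl-1-(triisopropylsilyloxy)-6-[(triisopropylsilyloxy)methyl]-7-oxabicyclo[2.2.1]hept-5-en-2-endo-yl]carbonyl}oxazolidin-2-one, absolute configuration as in the SMILES (bridged silyl ketal, not isolated) | CC(C)[Si](OCC1=C[C@H]2[C@H](C(C)C)[C@@H](C(=O)N3CCOC3=O)[C@]1(O[Si](C(C)C)(C(C)C)C(C)C)O2)(C(C)C)C(C)C | intermediate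
11 | (4R,5R,6R)-4-hydroxy-6-(2-oxo-1,3-oxazolidine-3-carbonyl)-5-(propan-2-yl)-2-{[tri(propan-2-yl)silyl]oxymethyl}cyclohex-2-en-1-one (4-OH cis to 5-isopropyl, 6-acyl trans to it) | CC(C)[Si](OCC1=C[C@H](O)[C@H](C(C)C)[C@@H](C(=O)N2CCOC2=O)C1=O)(C(C)C)C(C)C | intermediate
12 | 2-(trimethylsilyl)ethyl (1R,5R,6R)-5-hydroxy-2-oxo-6-(propan-2-yl)-3-{[tri(propan-2-yl)silyl]oxymethyl}cyclohex-3-ene-1-carboxylate | CC(C)[Si](OCC1=C[C@H](O)[C@H](C(C)C)[C@@H](C(=O)OCC[Si](C)(C)C)C1=O)(C(C)C)C(C)C | intermediate
13 | (1R,5R,6R)-5-hydroxy-3-(hydroxymethyl)-2-oxo-6-(propan-2-yl)cyclohex-3-ene-1-carboxylic acid (β-keto acid, not isolated) | OCC1=C[C@H](O)[C@H](C(C)C)[C@@H](C(=O)O)C1=O | intermediate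
14 | (4R,5S)-4-hydroxy-2-(hydroxymethyl)-5-(propan-2-yl)cyclohex-2-en-1-one (OH cis to isopropyl) | OCC1=C[C@H](O)[C@H](C(C)C)CC1=O | intermediate
15 | tigloyl chloride [(E)-2-methylbut-2-enoyl chloride] | C/C=C(\C)C(=O)Cl | starting material
16 | [(3R,4S)-3-{[(E)-2-methylbut-2-enoyl]oxy}-6-oxo-4-(propan-2-yl)cyclohex-1-en-1-yl]methyl (E)-2-methylbut-2-enoate | C/C=C(\C)C(=O)OCC1=C[C@H](OC(=O)/C(C)=C/C)[C@H](C(C)C)CC1=O | intermediate
17 | [(3S,4S,5R)-5-acetyloxy-3-{[(E)-2-methylbut-2-enoyl]oxy}-6-oxo-4-(propan-2-yl)cyclohex-1-en-1-yl]methyl (E)-2-methylbut-2-enoate; route numbering 4S,5S,6R | C/C=C(\C)C(=O)OCC1=C[C@H](OC(=O)/C(C)=C/C)[C@H](C(C)C)[C@@H](OC(C)=O)C1=O | target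

Total step count: 8. Longest linear sequence: 7 steps (steps 1, 2, 4, 5, 6, 7, 8); step 3 is the convergent branch.

Steps most likely to fail

Step 4 (Proposed new method). Silyl transfer may outrun formation of the C1–C6 bond, so that the reaction stops at the conjugate-addition stage. Endo or facial selectivity may be poor or reversed. The Lewis acid may open the bridged adduct prematurely and trigger dehydration towards an arene. The fallback uses known chemistry and sets out from 5 and 9. The same copper complex is used for a vinylogous Mukaiyama–Michael addition in the presence of (CF3)2CHOH (CH2Cl2, −78 °C), which should give the anti butenolide adduct 3-{(3S)-4-methyl-3-[(2R)-5-oxo-4-{[tri(propan-2-yl)silyl]oxymethyl}-2,5-dihydrofuran-2-yl]pentanoyl}-1,3-oxazolidin-2-one F1, already carrying the C4 and C5 configurations. The ring is then closed by a titanium-mediated Dieckmann-type condensation (TiCl4, i-Pr2NEt, CH2Cl2, −78 to 0 °C): the chelated imide titanium enolate attacks the lactone carbonyl (C1) and the tetrahedral intermediate expels the C4 alkoxide. This comes back to the route at 11.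

Step 8. At 80 °C the enolised ketone may lose the C4 ester with aromatisation, and face selectivity of acetate delivery may be incomplete. The fallback sets out from 16. Soft enolisation (Me3SiOTf, Et3N, CH2Cl2, −78 °C) should give the cross-conjugated silyl dienol ether [(3R,4R)-3-{[(E)-2-methylbut-2-enoyl]oxy}-4-(propan-2-yl)-6-(trimethylsilyloxy)cyclohexa-1,5-dien-1-yl]methyl (E)-2-methylbut-2-enoate F2. This is oxidised at low temperature with Pb(OAc)4 (CH2Cl2, −20 °C), a Rubottom-type acetoxylation in which the oxidant approaches the face away from the C4 and C5 substituents. It comes back to the route at 17.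

Step 6. Basic fluoride may isomerise the γ-hydroxy enone or degrade the 2-(hydroxymethyl) enone, and cleavage of the primary TIPS ether may lag behind the ester fragmentation. The fallback sets out from 11 and replaces steps 5 and 6. Alcoholysis with allyl alcohol (Yb(OTf)3 cat., CH2Cl2) should give prop-2-en-1-yl (1R,5R,6R)-5-hydroxy-2-oxo-6-(propan-2-yl)-3-{[tri(propan-2-yl)silyl]oxymethyl}cyclohex-3-ene-1-carboxylate F3. Neutral deallylation–decarboxylation with Pd(PPh3)4 (zerovalent palladium, 5 mol %) and HCO2H/Et3N in THF at rt should give (4R,5S)-4-hydroxy-5-(propan-2-yl)-2-{[tri(propan-2-yl)silyl]oxymethyl}cyclohex-2-en-1-one F4. Desilylation under acidic fluoride (HF·pyridine, THF–pyridine, 0 °C) comes back to the route at 14.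

Further compounds

F1 | step 4 | 3-{(3S)-4-methyl-3-[(2R)-5-oxo-4-{[tri(propan-2-yl)silyl]oxymethyl}-2,5-dihydrofuran-2-yl]pentanoyl}-1,3-oxazolidin-2-one | CC(C)[Si](OCC1=C[C@H](OC1=O)[C@H](C(C)C)CC(=O)N2CCOC2=O)(C(C)C)C(C)C
F2 | step 8 | [(3R,4R)-3-{[(E)-2-methylbut-2-enoyl]oxy}-4-(propan-2-yl)-6-(trimethylsilyloxy)cyclohexa-1,5-dien-1-yl]methyl (E)-2-methylbut-2-enoate | C/C=C(\C)C(=O)OCC1=C[C@H](OC(=O)/C(C)=C/C)[C@H](C(C)C)C=C1O[Si](C)(C)C
F3 | step 6 | prop-2-en-1-yl (1R,5R,6R)-5-hydroxy-2-oxo-6-(propan-2-yl)-3-{[tri(propan-2-yl)silyl]oxymethyl}cyclohex-3-ene-1-carboxylate | CC(C)[Si](OCC1=C[C@H](O)[C@H](C(C)C)[C@@H](C(=O)OCC=C)C1=O)(C(C)C)C(C)C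
F4 | step 6 | (4R,5S)-4-hydroxy-5-(propan-2-yl)-2-{[tri(propan-2-yl)silyl]oxymethyl}cyclohex-2-en-1-one | CC(C)[Si](OCC1=C[C@H](O)[C@H](C(C)C)CC1=O)(C(C)C)C(C)C
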